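## Retrosynthetic overview

1. The target is the dienol acetate of bicyclic aldehyde 20; 20 comes from the exocyclic methylene lactone 18 by hydroboration–oxidation, and 18 from the ester 17 by demethoxycarbonylation.
2. The nine-membered carbocycle (second ring formed) is closed at C8–C1 by an In(III) Conia-ene reaction of dienyne lactone 16; the γ-lactone is the first ring formed (step 4).
3. The (E)-trisubstituted olefin of 16 comes from Nozaki–Hiyama–Kishi coupling of vinyl bromide 12 with (Z)-enynal 6, then Myers reductive 1,3-transposition.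
4. Enynal 6 (C-a and C1–C4, with the Z-olefin and the alkyne) comes from furfural by ring-opening of 2-furylcarbene.
5. Lactone 12 comes from (S)-citronellal by photoredox/enamine α-malonylation (C9) and asymmetric 2-bromoallylation with lactonisation (C7).

Assumption: labels used below are C-a (enol CH), C1–C9 round the carbocycle from the enol-bearing carbon (C7 carries O, C8 the lactone carbonyl, C9 the side chain) and C10 (side-chain stereocentre); the two chiral controllers are used as whichever enantiomer gives the facial sense stated.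

## Route

Step 1
Reactants: 1 furfural; 2 4-methylbenzenesulfonohydrazide
Product: 3 N'-[(E)-furan-2-ylmethylidene]-4-methylbenzenesulfonohydrazide
Conditions: MeOH, rt
Reagents that add atoms: none
Why: Condensation of the aldehyde with the sulfonyl hydrazide gives the (E)-tosylhydrazone and creates no stereocentre.

Step 2
Reactants: 3 N'-[(E)-furan-2-ylmethylidene]-4-methylbenzenesulfonohydrazide
Product: 6 (2Z)-pent-2-en-4-ynal, via sodium salt 4 (not isolated), via 2-(diazomethyl)furan 5 (not isolated)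
Conditions: NaH, THF, 0 °C; evaporate; flash vacuum pyrolysis 250 °C, 0.1 Torr, trap at −78 °C
Reagents that add atoms: none
Why: Bamford–Stevens decomposition gives 2-furyldiazomethane and then 2-furylcarbene, whose ring-opening (Hoffmann–Shechter reaction) destroys the furan, passes its C3=C4 bond on as the (Z)-olefin and turns C2 plus the carbene carbon into the terminal alkyne.

Step 3
Reactants: 7 (S)-citronellal; 8 dimethyl 2-bromopropanedioate
Product: 9 dimethyl 2-[(2R,3S)-3,7-dimethyl-1-oxooct-6-en-2-yl]propanedioate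
Conditions: [Ru(bpy)3]Cl2 (0.5 mol %), (2R,5S)-2-tert-butyl-3,5-dimethylimidazolidin-4-one·TfOH (20 mol %), 2,6-lutidine, DMF, visible light, rt; used crude
Reagents that add atoms: none
Why: In this MacMillan photoredox/enamine α-alkylation the malonyl radical adds to the Si face of the (E)-enamine left open by the imidazolidinone, which sets C9 (R) under catalyst control beside the untouched citronellal centre.

Step 4
Reactants: 9 dimethyl 2-[(2R,3S)-3,7-dimethyl-1-oxooct-6-en-2-yl]propanedioate; 10 2,3-dibromoprop-1-ene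
Product: 12 methyl (4R,5S)-5-(2-bromoprop-2-en-1-yl)-4-[(2S)-6-methylhept-5-en-2-yl]-2-oxooxolane-3-carboxylate, via hydroxy diester 11 (not isolated)
Conditions: CrCl2 (3 equiv), Kishi oxazoline–sulfonamide ligand (3.3 equiv), Et3N, THF, 0 °C → rt; aqueous work-up; then PPTS (cat.), PhMe, 60 °C
Reagents that add atoms: none
Why: In this asymmetric Nozaki–Hiyama–Kishi 2-bromoallylation the ligand-bound allylchromium attacks the Si face of the aldehyde (reagent control over the weak Felkin bias) to set C7 (S), and the γ-hydroxy malonate then closes to the trans-4,5-disubstituted γ-lactone (C3 stays epimerisable until step 7).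

Step 5
Reactants: 12 methyl (4R,5S)-5-(2-bromoprop-2-en-1-yl)-4-[(2S)-6-methylhept-5-en-2-yl]-2-oxooxolane-3-carboxylate; 6 (2Z)-pent-2-en-4-ynal
Product: 13 methyl (4R,5S)-5-[(4Z)-3-hydroxy-2-methylidenehept-4-en-6-yn-1-yl]-4-[(2S)-6-methylhept-5-en-2-yl]-2-oxooxolane-3-carboxylate
Conditions: CrCl2 (4 equiv), NiCl2 (2 mol %), DMSO, rt
Reagents that add atoms: none
Why: Ni/Cr-mediated Nozaki–Hiyama–Kishi coupling adds the alkenylchromium 1,2 to the enal without touching lactone, ester, alkyne or the (Z)-olefin, and the new carbinol centre (both epimers) is erased in step 6.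

Step 6
Reactants: 13 methyl (4R,5S)-5-[(4Z)-3-hydroxy-2-methylidenehept-4-en-6-yn-1-yl]-4-[(2S)-6-methylhept-5-en-2-yl]-2-oxooxolane-3-carboxylate
Product: 16 methyl (4R,5S)-5-[(2E,4Z)-2-methylhepta-2,4-dien-6-yn-1-yl]-4-[(2S)-6-methylhept-5-en-2-yl]-2-oxooxolane-3-carboxylate, via sulfonylhydrazine adduct 14 (not isolated), via allylic diazene 15 (not isolated)
Conditions: 2-nitrobenzenesulfonohydrazide (NBSH), PPh3, DEAD, N-methylmorpholine, −30 °C → rt
Reagents that add atoms: none
Why: Myers reductive 1,3-transposition (Mitsunobu displacement by NBSH, sulfinate loss, retro-ene loss of N2) moves the double bond into conjugation and puts H on the former CH2, the (E)-olefin (C3 cis to the new methyl) being expected because A(1,2) strain keeps the dienyne arm away from C6 in the cyclic transition state.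

Step 7
Reactants: 16 methyl (4R,5S)-5-[(2E,4Z)-2-methylhepta-2,4-dien-6-yn-1-yl]-4-[(2S)-6-methylhept-5-en-2-yl]-2-oxooxolane-3-carboxylate
Product: 17 methyl (1S,3Z,5E,8S,11R)-6-methyl-11-[(2S)-6-methylhept-5-en-2-yl]-2-methylidene-10-oxo-9-oxabicyclo[6.2.1]undeca-3,5-diene-1-carboxylate
Conditions: In(NTf2)3 (10 mol %), PhMe, 90 °C, 2 mM
Reagents that add atoms: none
Why: Indium(III)-catalysed Conia-ene cyclisation (precedented for six- to fifteen-membered rings from ω-alkynyl β-dicarbonyls) joins the enolised α-carbomethoxy lactone carbon 9-exo-dig to the internal alkyne carbon, and since only the face cis to the C7 arm can reach the alkyne the quaternary C8 is set by the ring.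

Step 8
Reactants: 17 methyl (1S,3Z,5E,8S,11R)-6-methyl-11-[(2S)-6-methylhept-5-en-2-yl]-2-methylidene-10-oxo-9-oxabicyclo[6.2.1]undeca-3,5-diene-1-carboxylate
Product: 18 (1S,3Z,5E,8S,11R)-6-methyl-11-[(2S)-6-methylhept-5-en-2-yl]-2-methylidene-9-oxabicyclo[6.2.1]undeca-3,5-dien-10-one
Conditions: LiCl, DMSO–H2O, 110 °C
Reagents that add atoms: none
Why: Krapcho demethoxycarbonylation (chloride SN2 at the methyl group, then decarboxylation) gives a bridgehead ester enolate that can only be protonated to the bridged (8S) lactone.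

Step 9
Reactants: 18 (1S,3Z,5E,8S,11R)-6-methyl-11-[(2S)-6-methylhept-5-en-2-yl]-2-methylidene-9-oxabicyclo[6.2.1]undeca-3,5-dien-10-one
Product: 20 (1S,3Z,5E,8S,11R)-6-methyl-11-[(2S)-6-methylhept-5-en-2-yl]-10-oxo-9-oxabicyclo[6.2.1]undeca-3,5-diene-2-carbaldehyde, via B-alkyl-9-BBN adduct 19 (not isolated)
Conditions: 9-BBN, THF, 0 °C → rt; then NMO, TPAP (5 mol %), 4 Å MS, CH2Cl2, rt
Reagents that add atoms: 4-methylmorpholine N-oxide (NMO), C[N+]1([O-])CCOCC1
Why: 9-BBN hydroborates only the least hindered 1,1-disubstituted terminal alkene with boron on the CH2, and NMO/TPAP oxidation of the alkylborane stops at the aldehyde (hydroboration–oxidation; the new α-centre is lost in step 10).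

Step 10
Reactants: 20 (1S,3Z,5E,8S,11R)-6-methyl-11-[(2S)-6-methylhept-5-en-2-yl]-10-oxo-9-oxabicyclo[6.2.1]undeca-3,5-diene-2-carbaldehyde
Product: 21 [(Z)-[(1S,3Z,5E,8S,11R)-6-methyl-11-[(2S)-6-methylhept-5-en-2-yl]-10-oxo-9-oxabicyclo[6.2.1]undeca-3,5-dien-2-ylidene]methyl] acetate (target)
Conditions: Ac2O, Et3N, DMAP (cat.), CH2Cl2, 0 °C → rt
Reagents that add atoms: acetic anhydride, CC(=O)OC(C)=O
Why: Amine-mediated enolisation of the single α-hydrogen and O-acetylation of the extended enolate (dienol acetate formation) give the conjugated trienyl acetate, the isomer with acetoxy cis to C8 and anti to the diene being the expected major one.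

## Compound list

1 | furfural | O=Cc1ccco1 | starting material
2 | 4-methylbenzenesulfonohydrazide | Cc1ccc(cc1)S(=O)(=O)NN | starting material
3 | N'-[(E)-furan-2-ylmethylidene]-4-methylbenzenesulfonohydrazide | Cc1ccc(cc1)S(=O)(=O)N/N=C/c1ccco1 | intermediate
4 | sodium salt of 3 | Cc1ccc(cc1)S(=O)(=O)[N-]/N=C/c1ccco1.[Na+] | intermediate
5 | 2-(diazomethyl)furan | [N-]=[N+]=Cc1ccco1 | intermediate
6 | (2Z)-pent-2-en-4-ynal | O=C/C=C\C#C | intermediate
7 | (S)-citronellal, (3S)-3,7-dimethyloct-6-enal | O=CC[C@@H](C)CCC=C(C)C | starting material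
8 | dimethyl 2-bromopropanedioate | COC(=O)C(Br)C(=O)OC | starting material
9 | dimethyl 2-[(2R,3S)-3,7-dimethyl-1-oxooct-6-en-2-yl]propanedioate | O=C[C@H]([C@@H](C)CCC=C(C)C)C(C(=O)OC)C(=O)OC | intermediate
10 | 2,3-dibromoprop-1-ene | C=C(Br)CBr | starting material
11 | dimethyl 2-[(1R,2S)-1-[(1S)-3-bromo-1-hydroxybut-3-en-1-yl]-2,6-dimethylhept-5-en-1-yl]propanedioate | COC(=O)C(C(=O)OC)[C@@H]([C@@H](C)CCC=C(C)C)[C@@H](O)CC(Br)=C | intermediate
12 | methyl (4R,5S)-5-(2-bromoprop-2-en-1-yl)-4-[(2S)-6-methylhept-5-en-2-yl]-2-oxooxolane-3-carboxylate (C-3 epimers) | COC(=O)C1C(=O)O[C@@H](CC(Br)=C)[C@@H]1[C@@H](C)CCC=C(C)C | intermediate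
13 | methyl (4R,5S)-5-[(4Z)-3-hydroxy-2-methylidenehept-4-en-6-yn-1-yl]-4-[(2S)-6-methylhept-5-en-2-yl]-2-oxooxolane-3-carboxylate (carbinol and C-3 epimers) | COC(=O)C1C(=O)O[C@@H](CC(=C)C(O)/C=C\C#C)[C@@H]1[C@@H](C)CCC=C(C)C | intermediate
14 | N-allylic N-(2-nitrophenylsulfonyl)hydrazine from 13 | COC(=O)C1C(=O)O[C@@H](CC(=C)C(/C=C\C#C)N(N)S(=O)(=O)c2ccccc2[N+](=O)[O-])[C@@H]1[C@@H](C)CCC=C(C)C | intermediate
15 | allylic monoalkyl diazene from 14 | COC(=O)C1C(=O)O[C@@H](CC(=C)C(/C=C\C#C)N=N)[C@@H]1[C@@H](C)CCC=C(C)C | intermediate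
16 | methyl (4R,5S)-5-[(2E,4Z)-2-methylhepta-2,4-dien-6-yn-1-yl]-4-[(2S)-6-methylhept-5-en-2-yl]-2-oxooxolane-3-carboxylate (C-3 epimers) | COC(=O)C1C(=O)O[C@@H](C/C(C)=C/C=C\C#C)[C@@H]1[C@@H](C)CCC=C(C)C | intermediate
17 | methyl (1S,3Z,5E,8S,11R)-6-methyl-11-[(2S)-6-methylhept-5-en-2-yl]-2-methylidene-10-oxo-9-oxabicyclo[6.2.1]undeca-3,5-diene-1-carboxylate | C=C1/C=C\C=C(/C)C[C@@H]2OC(=O)[C@@]1(C(=O)OC)[C@H]2[C@@H](C)CCC=C(C)C | intermediate
18 | (1S,3Z,5E,8S,11R)-6-methyl-11-[(2S)-6-methylhept-5-en-2-yl]-2-methylidene-9-oxabicyclo[6.2.1]undeca-3,5-dien-10-one | C=C1/C=C\C=C(/C)C[C@@H]2OC(=O)[C@H]1[C@H]2[C@@H](C)CCC=C(C)C | intermediate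
19 | B-alkyl-9-BBN adduct of 18 (boron on the former CH2) | C(B3C4CCCC3CCC4)C1/C=C\C=C(/C)C[C@@H]2OC(=O)[C@H]1[C@H]2[C@@H](C)CCC=C(C)C | intermediate
20 | (1S,3Z,5E,8S,11R)-6-methyl-11-[(2S)-6-methylhept-5-en-2-yl]-10-oxo-9-oxabicyclo[6.2.1]undeca-3,5-diene-2-carbaldehyde (C-2 epimers) | O=CC1/C=C\C=C(/C)C[C@@H]2OC(=O)[C@H]1[C@H]2[C@@H](C)CCC=C(C)C | intermediate
21 | [(Z)-[(1S,3Z,5E,8S,11R)-6-methyl-11-[(2S)-6-methylhept-5-en-2-yl]-10-oxo-9-oxabicyclo[6.2.1]undeca-3,5-dien-2-ylidene]methyl] acetate | CC(=O)O/C=C1/C=C\C=C(/C)C[C@@H]2OC(=O)[C@H]1[C@H]2[C@@H](C)CCC=C(C)C | target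

## Step count and risks

Total step count: 10. Longest linear sequence: 8 (steps 3–10 from (S)-citronellal); the furfural branch (steps 1–2) joins at step 5.

The three steps most likely to fail:

**Step 7 (nine-membered Conia-ene closure).** Oligomerisation or Lewis-acid damage to the dienyne may win over ring closure. The fallback sets out from 16 and comes back at 17. Bromoboration of the terminal alkyne with B-bromo-9-BBN, then protonolysis with AcOH, gives the 2-bromo-1,3-diene lactone F1. A Pd(0)-catalysed intramolecular C-alkenylation of the malonate-type carbon (Pd2(dba)3, t-Bu3P, Cs2CO3, PhMe, high dilution) then closes the ring by cross-coupling instead of alkyne activation.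

**Step 6 (Myers transposition on a doubly allylic carbinol).** Possible failures are SN2′ Mitsunobu attack, hydrogen delivery to the enyne side, C-alkylation by the acidic C8–H, or E/Z erosion. The fallback sets out from 12 and comes back at 16. TBAF-mediated dehydrobromination gives the terminal alkyne lactone F2. Zr-catalysed carboalumination (Me3Al, Cp2ZrCl2), transmetalation with ZnCl2 and Pd-catalysed Negishi coupling with (Z)-(4-chlorobut-3-en-1-yn-1-yl)trimethylsilane give the silylated dienyne lactone F3; this fixes the (E)-olefin by syn-carbometalation. K2CO3 in MeOH then removes the silyl group.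

**Step 10 (enol acetate geometry).** Direct acetylation may give a mixture of enol isomers. The fallback sets out from 20 and comes back at 21. TBSOTf and Et3N convert the aldehyde into the silyl dienol ether F4, which is stable enough to be equilibrated and separated as the isomer with oxygen cis to C8. Ac2O with catalytic CsF then exchanges silyl for acetyl with retention of the enol geometry.

## Further compounds

F1 | step 7 | methyl (4R,5S)-5-[(2E,4Z)-6-bromo-2-methylhepta-2,4,6-trien-1-yl]-4-[(2S)-6-methylhept-5-en-2-yl]-2-oxooxolane-3-carboxylate | COC(=O)C1C(=O)O[C@@H](C/C(C)=C/C=C\C(Br)=C)[C@@H]1[C@@H](C)CCC=C(C)C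
F2 | step 6 | methyl (4R,5S)-4-[(2S)-6-methylhept-5-en-2-yl]-2-oxo-5-(prop-2-yn-1-yl)oxolane-3-carboxylate | COC(=O)C1C(=O)O[C@@H](CC#C)[C@@H]1[C@@H](C)CCC=C(C)C
F3 | step 6 | methyl (4R,5S)-5-[(2E,4Z)-2-methyl-7-(trimethylsilyl)hepta-2,4-dien-6-yn-1-yl]-4-[(2S)-6-methylhept-5-en-2-yl]-2-oxooxolane-3-carboxylate | COC(=O)C1C(=O)O[C@@H](C/C(C)=C/C=C\C#C[Si](C)(C)C)[C@@H]1[C@@H](C)CCC=C(C)C
F4 | step 10 | (1S,2Z,3Z,5E,8S,11R)-2-{[tert-butyl(dimethyl)silyl]oxymethylidene}-6-methyl-11-[(2S)-6-methylhept-5-en-2-yl]-9-oxabicyclo[6.2.1]undeca-3,5-dien-10-one | CC(C)(C)[Si](C)(C)O/C=C1/C=C\C=C(/C)C[C@@H]2OC(=O)[C@H]1[C@H]2[C@@H](C)CCC=C(C)C
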